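**Retrosynthetic overview**

- The target, a 12-oxo C20-gibberellin 7,19-dioic acid with a formyl group on C10, is traced back to its dimethyl ester, and this to a tetracyclic 10α,20α-epoxide in which ring A is still seven-membered (C10–C20–C1–C2–C3–C4–C5). An epoxide-to-aldehyde 1,2-shift moves C1 from C20 to C10, expels C20 as the formyl group and leaves six-membered ring A.
- Enabling feature: C20 is a CHO on quaternary C10 next to the C1 methylene, which is the retron of a ring contraction of a trisubstituted cycloheptene oxide. The C19 carboxyl on C4 is 1,3-cis to C20 across C5, so it can deliver the epoxide oxygen to the α face (iodolactone, then epoxy ester); C1 must then migrate on the β face, giving the trans A/B fusion.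
- Ring D: gold-catalysed 5-exo-dig closure of the C12 silyl enol ether onto the C8 propargyl group. Ring B: reductive Heck cyclization of the C10 alkenyl triflate onto C9 of a C8-quaternary cyclohexadienone (sets C8 and C9).
- Ring C: aldehyde Michael addition, Robinson annulation and dehydrogenation. C4: copper-catalysed asymmetric conjugate methylation of a cycloheptenone ester with aldol trapping at C5.
- Order of ring formation: seven-membered precursor of ring A (from cycloheptane-1,3-dione), then C, B, D, and last ring A by contraction.

Key step: step 15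

Remark: locants C1–C20 in names are those of the gibberellane skeleton; β is the face of H5 and H9, α the face of C19 and C20.
Remark: the ligand enantiomers used in step 3 and in the rhodium fallback for step 10 are assumed to give the stated sense; if not, the enantiomeric ligand is taken.

**Route**

Step 1
Reactants: 1 cycloheptane-1,3-dione
Product: 2 3-oxocyclohept-1-en-1-yl trifluoromethanesulfonate
Conditions: Tf2O, pyridine, CH2Cl2, −78 to 0 °C
Reagents that add atoms: trifluoromethanesulfonic anhydride, O=S(=O)(OS(=O)(=O)C(F)(F)F)C(F)(F)F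
Why: O-sulfonylation of the enol of the 1,3-diketone should give the vinylogous acyl triflate; no stereocentre is involved.

Step 2
Reactants: 2 3-oxocyclohept-1-en-1-yl trifluoromethanesulfonate
Product: 3 tert-butyl 3-oxocyclohept-1-ene-1-carboxylate
Conditions: Pd(OAc)2 (5 mol %), dppf (6 mol %), CO (1 atm), t-BuOH, Et3N, DMF, 70 °C
Reagents that add atoms: carbon monoxide, [C-]#[O+]; tert-butanol, CC(C)(C)O
Why: Palladium-catalysed alkoxycarbonylation of the alkenyl triflate (oxidative addition, CO insertion, capture of the acyl complex by the alcohol) should give the cyclic γ-keto enoate.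

Step 3
Reactants: 3 tert-butyl 3-oxocyclohept-1-ene-1-carboxylate, 4 methyl glyoxylate
Product: 6 tert-butyl (1R)-2-(1-hydroxy-2-methoxy-2-oxoethyl)-1-methyl-3-oxocycloheptane-1-carboxylate (mixture at the two aldol centres), via methylzinc enolate 5 (not isolated)
Conditions: Me2Zn, Cu(OTf)2 (5 mol %), chiral sulfonate-bearing imidazolinium salt (carbene precursor, 6 mol %), t-BuOMe, −30 °C; then 4, −78 °C; aq. NH4Cl
Reagents that add atoms: dimethylzinc, C[Zn]C
Why: Copper-catalysed asymmetric conjugate addition of the methylzinc reagent to the β-carbon (C4) of the cyclic γ-keto ester, with the chiral carbene ligand selecting the enantiotopic face (4R), is followed by aldol addition of the regiodefined zinc enolate to the glyoxylate at C5; the two aldol centres are removed in step 4.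

Step 4
Reactants: 6 tert-butyl (1R)-2-(1-hydroxy-2-methoxy-2-oxoethyl)-1-methyl-3-oxocycloheptane-1-carboxylate
Product: 8 tert-butyl (1R)-2-(2-methoxy-2-oxoethylidene)-1-methyl-3-oxocycloheptane-1-carboxylate (E/Z mixture), via methanesulfonate 7 (not isolated)
Conditions: MsCl, Et3N (3 equiv), CH2Cl2, 0 °C to rt
Reagents that add atoms: none
Why: Mesylation of the β-hydroxy ketone and E1cB elimination through the C5 enolate (aldol dehydration) should give the alkylidene keto diester.

Step 5
Reactants: 9 5-(trimethylsilyl)pent-4-yn-1-ol
Product: 10 5-(trimethylsilyl)pent-4-ynal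
Conditions: DMP (1,1,1-triacetoxy-1,1-dihydro-1,2-benziodoxol-3(1H)-one), CH2Cl2, rt
Reagents that add atoms: none
Why: Periodinane oxidation of the primary alcohol should stop at the aldehyde and leave the silyl alkyne untouched.

Step 6
Reactants: 8 tert-butyl (1R)-2-(2-methoxy-2-oxoethylidene)-1-methyl-3-oxocycloheptane-1-carboxylate, 10 5-(trimethylsilyl)pent-4-ynal
Product: 11 tert-butyl (1R,2R)-2-[3-formyl-1-methoxy-1-oxo-6-(trimethylsilyl)hex-5-yn-2-yl]-1-methyl-3-oxocycloheptane-1-carboxylate (epimers at the two side-chain centres C6 and C8)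
Conditions: pyrrolidine (20 mol %), PhCO2H (20 mol %), CH2Cl2, 0 °C to rt
Reagents that add atoms: none
Why: Enamine-catalysed Michael addition of the aldehyde occurs at C6, the unhindered terminus β to the ketone. C5 should then be set by kinetic protonation of the ring enol on the face opposite the bulky tert-butyl ester (H5 cis to the C4 methyl); an axial ester being less costly than an axial methyl should favour the same isomer on equilibration, and any C5 epimer is removed at 15 and recycled with base. C6 is corrected in step 12 and C8 is erased in step 8.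

Step 7
Reactants: 11 tert-butyl (1R,2R)-2-[3-formyl-1-methoxy-1-oxo-6-(trimethylsilyl)hex-5-yn-2-yl]-1-methyl-3-oxocycloheptane-1-carboxylate, 12 methyl vinyl ketone
Product: 14 tert-butyl (1R,2R)-2-{2-methoxy-2-oxo-1-[4-oxo-1-(3-(trimethylsilyl)prop-2-ynyl)cyclohex-2-en-1-yl]ethyl}-1-methyl-3-oxocycloheptane-1-carboxylate (epimers at C6 and C8), via keto aldehyde Michael adduct 13 (not isolated)
Conditions: pyrrolidine (30 mol %), AcOH, toluene, 60 °C
Reagents that add atoms: none
Why: Robinson annulation: enamine Michael addition of the α-branched aldehyde to the enone makes C8 quaternary, and aldol condensation of the methyl ketone onto the aldehyde closes ring C as the 4,4-disubstituted cyclohexenone; the C8 configuration does not matter because step 8 removes it.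

Step 8
Reactants: 14 tert-butyl (1R,2R)-2-{2-methoxy-2-oxo-1-[4-oxo-1-(3-(trimethylsilyl)prop-2-ynyl)cyclohex-2-en-1-yl]ethyl}-1-methyl-3-oxocycloheptane-1-carboxylate
Product: 15 tert-butyl (1R,2R)-2-{2-methoxy-2-oxo-1-[4-oxo-1-(3-(trimethylsilyl)prop-2-ynyl)cyclohexa-2,5-dien-1-yl]ethyl}-1-methyl-3-oxocycloheptane-1-carboxylate (epimers at C6)
Conditions: DDQ, 1,4-dioxane, 100 °C
Reagents that add atoms: none
Why: Quinone dehydrogenation of the enone through its dienol should give the cross-conjugated cyclohexadienone, which makes C8 non-stereogenic and offers two enone arms; the saturated cycloheptanone is not expected to react.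

Step 9
Reactants: 15 tert-butyl (1R,2R)-2-{2-methoxy-2-oxo-1-[4-oxo-1-(3-(trimethylsilyl)prop-2-ynyl)cyclohexa-2,5-dien-1-yl]ethyl}-1-methyl-3-oxocycloheptane-1-carboxylate
Product: 17 tert-butyl (1R,2R)-2-{2-methoxy-2-oxo-1-[4-oxo-1-(3-(trimethylsilyl)prop-2-ynyl)cyclohexa-2,5-dien-1-yl]ethyl}-1-methyl-3-(trifluoromethylsulfonyloxy)cyclohept-3-ene-1-carboxylate, via potassium enolate 16 (not isolated)
Conditions: KN(SiMe3)2, THF, −78 °C; then PhNTf2
Reagents that add atoms: N-phenylbis(trifluoromethanesulfonimide), O=S(=O)(N(c1ccccc1)S(=O)(=O)C(F)(F)F)C(F)(F)F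
Why: Kinetic deprotonation at the unhindered C20 methylene (C5–H is tertiary and next to quaternary C4; the dienone has no enolizable hydrogen) and O-triflation should give the less substituted enol triflate, fixing the C10=C20 double bond and the C5 configuration.

Step 10
Reactants: 17 tert-butyl (1R,2R)-2-{2-methoxy-2-oxo-1-[4-oxo-1-(3-(trimethylsilyl)prop-2-ynyl)cyclohexa-2,5-dien-1-yl]ethyl}-1-methyl-3-(trifluoromethylsulfonyloxy)cyclohept-3-ene-1-carboxylate
Product: 18 tricyclic diester: rings B and C cis-fused on the seven-membered ring; 5β-H, 9β-H, 8β-(3-trimethylsilylprop-2-ynyl), C10=C20 alkene, ring C 13-en-12-one, C19 tert-butyl ester, C7 methyl ester (C6 epimers)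
Conditions: Pd(OAc)2 (10 mol %), BINAP (12 mol %; matched ligand enantiomer), HCO2Na, DMF, 60 °C
Reagents that add atoms: none
Why: Reductive Heck cyclization: oxidative addition of the alkenyl triflate, 5-exo-trig syn-carbopalladation of one enone arm (C10–C9 bond, ring B, cis B/C fusion) and formate reduction of the palladium enolate, which has no syn β-hydrogen; the chiral bisphosphine is used to reinforce selection of the arm that puts H9 cis to H5 and the silylpropargyl group on the β face, so C8 and C9 are set together.

Step 11
Reactants: 18 tricyclic diester (C10=C20 alkene, C19 tert-butyl ester)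
Product: 19 iodolactone: 19,10α-γ-lactone with 20β-iodide; ring C enone, silyl alkyne and C7 methyl ester unchanged (C6 epimers)
Conditions: I2, NaHCO3, MeCN, 0 °C to rt
Reagents that add atoms: iodine, II
Why: Iodolactonization with loss of the tert-butyl group as isobutene: the C19 carbonyl oxygen is held on the α face at C4 and attacks the tertiary carbon C10 (5-exo, Markovnikov), so iodine must add anti on the β face at C20.

Step 12
Reactants: 19 iodolactone (19,10α-lactone, 20β-iodide)
Product: 20 tricyclic 10α,20α-epoxide: C19 and C7 methyl esters, 6β-ester, terminal alkyne, ring C enone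
Conditions: NaOMe, MeOH, 0 °C to rt
Reagents that add atoms: sodium methoxide, [Na+].[O-]C
Why: Methoxide opens the lactone at C19 and the freed C10 alkoxide displaces the anti-periplanar C20 iodide with inversion (the standard iodolactone-to-epoxy-ester conversion), giving the α-epoxide; the same base removes the alkynyl silyl group and should equilibrate C6 to the more stable 6β-ester, trans to the C4 substituent on C5.

Step 13
Reactants: 20 tricyclic 10α,20α-epoxide (ring C enone, terminal alkyne)
Product: 22 tert-butyldimethylsilyl enol ether (C12–O–Si, C12=C13) of the epoxy diester, via lithium enolate 21 (not isolated)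
Conditions: LiBH(s-Bu)3, THF, −78 °C; then TBSCl, HMPA, −78 to 0 °C
Reagents that add atoms: tert-butyldimethylsilyl chloride, CC(C)(C)[Si](C)(C)Cl
Why: Conjugate hydride reduction of the β-unsubstituted enone by the hindered borohydride and O-silylation of the enolate should give the C12–C13 silyl enol ether regiospecifically; epoxide and esters are inert at this temperature.

Step 14
Reactants: 22 tert-butyldimethylsilyl enol ether of the epoxy diester
Product: 23 tetracyclic keto epoxide: bicyclo[3.2.1]octan-12-one with C16=C17 exocyclic methylene, 10α,20α-epoxide in the seven-membered ring, dimethyl ester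
Conditions: Ph3PAuCl (5 mol %), AgNTf2 (5 mol %), CH2Cl2, H2O (2 equiv), rt
Reagents that add atoms: none
Why: Gold-catalysed 5-exo-dig carbocyclization of the silyl enol ether onto the activated terminal alkyne (Conia-ene type) forms the C13–C16 bond and, after protodeauration, the exocyclic methylene; C13 can only form on the β face, where the propargyl group on C8 sits.

Step 15
Reactants: 23 tetracyclic keto epoxide (10α,20α-epoxide, seven-membered ring)
Product: 24 dimethyl ester of the target (C20 aldehyde on C10, six-membered ring A, trans A/B fusion)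
Conditions: methylaluminium bis(4-bromo-2,6-di-tert-butylphenoxide) (2.5 equiv), CH2Cl2, −78 to −20 °C
Reagents that add atoms: none
Why: The bulky aluminium Lewis acid binds the epoxide oxygen and ionizes the tertiary C10–O bond; as positive charge builds at C10, the C20–C1 ring bond on the β face, anti to the departing α oxygen, shifts from C20 to C10 and C20 becomes the formyl carbon (Meinwald-type semipinacol rearrangement, the reaction type by which 1-alkylcycloalkene oxides contract to 1-alkylcycloalkanecarbaldehydes with this reagent). Ring A (C10, C1, C2, C3, C4, C5) is not closed by joining chain ends; it arises from the seven-membered ring C10–C20–C1–C2–C3–C4–C5 by this suprafacial 1,2-alkyl shift, which excises C20. The only new stereocentre, quaternary C10, is set with inversion: C1 enters on the β face and C20 is pushed to the α face, so the trans A/B fusion and the α-formyl group follow from the α-epoxide, which the α-C19 carboxyl fixed through the iodolactone. The step needs migration of C1 in preference to the C20 hydride shift (which would give the cycloheptanone) and to proton loss from C9 or C5; the very hindered aluminium phenoxide is the promoter known to favour alkyl over hydride shift, and C10 is the only tertiary epoxide carbon. The aldehyde formed has no α-hydrogen, so C10 cannot epimerize afterwards.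

Step 16
Reactants: 24 dimethyl ester of the target
Product: 25 target diacid (12-oxo C20-gibberellin 7,19-dioic acid with a C10 formyl group)
Conditions: LiSPr, HMPA, 25 °C; then 1 M HCl
Reagents that add atoms: none
Why: SN2 demethylation of both methyl esters by thiolate at the methyl carbons does not depend on access to the hindered C19 carbonyl and should leave aldehyde, ketone and exocyclic alkene intact; acidification gives the diacid, which may equilibrate with its 19,20-lactol form.

**Compound list**

1 | cycloheptane-1,3-dione | O=C1CCCCC(=O)C1 | starting material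
2 | 3-oxocyclohept-1-en-1-yl trifluoromethanesulfonate | O=C1C=C(OS(=O)(=O)C(F)(F)F)CCCC1 | intermediate
3 | tert-butyl 3-oxocyclohept-1-ene-1-carboxylate | O=C1C=C(C(=O)OC(C)(C)C)CCCC1 | intermediate
4 | methyl glyoxylate | COC(=O)C=O | starting material
5 | methylzinc enolate of tert-butyl (1R)-1-methyl-3-oxocycloheptane-1-carboxylate | C[C@@]1(C(=O)OC(C)(C)C)CCCCC(O[Zn]C)=C1 | intermediate (not isolated)
6 | tert-butyl (1R)-2-(1-hydroxy-2-methoxy-2-oxoethyl)-1-methyl-3-oxocycloheptane-1-carboxylate (mixture at the aldol centres) | C[C@@]1(C(=O)OC(C)(C)C)CCCCC(=O)C1C(O)C(=O)OC | intermediate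
7 | methanesulfonate of 6 | C[C@@]1(C(=O)OC(C)(C)C)CCCCC(=O)C1C(OS(C)(=O)=O)C(=O)OC | intermediate (not isolated)
8 | tert-butyl (1R)-2-(2-methoxy-2-oxoethylidene)-1-methyl-3-oxocycloheptane-1-carboxylate (E/Z mixture) | C[C@@]1(C(=O)OC(C)(C)C)CCCCC(=O)C1=CC(=O)OC | intermediate
9 | 5-(trimethylsilyl)pent-4-yn-1-ol | C[Si](C)(C)C#CCCCO | starting material
10 | 5-(trimethylsilyl)pent-4-ynal | C[Si](C)(C)C#CCCC=O | intermediate
11 | tert-butyl (1R,2R)-2-[3-formyl-1-methoxy-1-oxo-6-(trimethylsilyl)hex-5-yn-2-yl]-1-methyl-3-oxocycloheptane-1-carboxylate (epimers at C6, C8) | C[C@@]1(C(=O)OC(C)(C)C)CCCCC(=O)[C@@H]1C(C(=O)OC)C(C=O)CC#C[Si](C)(C)C | intermediate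
12 | methyl vinyl ketone | CC(=O)C=C | starting material
13 | keto aldehyde Michael adduct of 11 and 12 (C8 quaternary) | C[C@@]1(C(=O)OC(C)(C)C)CCCCC(=O)[C@@H]1C(C(=O)OC)C(C=O)(CC#C[Si](C)(C)C)CCC(C)=O | intermediate (not isolated)
14 | cyclohex-2-enone 14 (ring C, C8 quaternary; epimers at C6, C8) | C[C@@]1(C(=O)OC(C)(C)C)CCCCC(=O)[C@@H]1C(C(=O)OC)C2(CC#C[Si](C)(C)C)C=CC(=O)CC2 | intermediate
15 | cyclohexa-2,5-dienone 15 (epimers at C6) | C[C@@]1(C(=O)OC(C)(C)C)CCCCC(=O)[C@@H]1C(C(=O)OC)C2(CC#C[Si](C)(C)C)C=CC(=O)C=C2 | intermediate
16 | potassium C10–C20 enolate of 15 | C[C@@]1(C(=O)OC(C)(C)C)CCCC=C(O[K])[C@@H]1C(C(=O)OC)C2(CC#C[Si](C)(C)C)C=CC(=O)C=C2 | intermediate (not isolated)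
17 | C10 alkenyl triflate (C10=C20) | C[C@@]1(C(=O)OC(C)(C)C)CCCC=C(OS(=O)(=O)C(F)(F)F)[C@@H]1C(C(=O)OC)C2(CC#C[Si](C)(C)C)C=CC(=O)C=C2 | intermediate
18 | tricyclic diester (5β-H, 9β-H, 8β-silylpropargyl, C10=C20, 13-en-12-one; C6 epimers) | C[C@@]1(C(=O)OC(C)(C)C)CCCC=C2[C@@H]1C(C(=O)OC)[C@@]3(CC#C[Si](C)(C)C)C=CC(=O)C[C@@H]23 | intermediate
19 | iodolactone (19,10α-lactone, 20β-iodide; C6 epimers) | O=C1O[C@@]23[C@H](I)CCC[C@]1(C)[C@H]2C(C(=O)OC)[C@@]4(CC#C[Si](C)(C)C)C=CC(=O)C[C@@H]34 | intermediate
20 | tricyclic 10α,20α-epoxide, dimethyl ester, 6β-ester, terminal alkyne | C[C@@]1(C(=O)OC)CCC[C@@H]2O[C@]23[C@@H]1[C@H](C(=O)OC)[C@@]4(CC#C)C=CC(=O)C[C@@H]34 | intermediate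
21 | lithium C12–C13 enolate of the reduced enone | C[C@@]1(C(=O)OC)CCC[C@@H]2O[C@]23[C@@H]1[C@H](C(=O)OC)[C@@]4(CC#C)CC=C(O[Li])C[C@@H]34 | intermediate (not isolated)
22 | tert-butyldimethylsilyl enol ether (C12=C13) of the epoxy diester | C[C@@]1(C(=O)OC)CCC[C@@H]2O[C@]23[C@@H]1[C@H](C(=O)OC)[C@@]4(CC#C)CC=C(O[Si](C)(C)C(C)(C)C)C[C@@H]34 | intermediate
23 | tetracyclic keto epoxide (12-ketone, 16-methylene, 10α,20α-epoxide, dimethyl ester) | C=C1C[C@]23C[C@H]1C(=O)C[C@H]2[C@]14O[C@H]1CCC[C@@](C)(C(=O)OC)[C@H]4[C@@H]3C(=O)OC | intermediate
24 | dimethyl ester of the target | C=C1C[C@]23C[C@H]1C(=O)C[C@H]2[C@]1(C=O)CCC[C@@](C)(C(=O)OC)[C@H]1[C@@H]3C(=O)OC | intermediate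
25 | target diacid (12-oxo C20-gibberellin 7,19-dioic acid with a C10 formyl group) | C=C1C[C@]23C[C@H]1C(=O)C[C@H]2[C@]1(C=O)CCC[C@@](C)(C(=O)O)[C@H]1[C@@H]3C(=O)O | target

**Step count**

Total: 16 steps. Longest linear sequence: 15 steps (1 to 25 through steps 1–4 and 6–16); step 5 is a one-step side branch.

**Steps most likely to fail**

Step 10. The alkenylpalladium intermediate may be reduced by formate before it cyclizes, may insert into the silylalkyne instead of the enone, or may select the other enone arm (giving the C8/C9-epimeric series). The fallback sets out from 17: Miyaura borylation (bis(pinacolato)diboron, PdCl2(dppf), KOAc, dioxane) should give the alkenyl pinacol boronate F1, and rhodium-catalysed asymmetric intramolecular 1,4-addition ([Rh(OH)(cod)]2, (R)-BINAP, aqueous dioxane, 60 °C) closes ring B under ligand control with protonation of the rhodium enolate by water. It comes back to the route at 18.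

Step 15. The C20 hydride may shift in place of C1 (giving the cycloheptanone), a proton may be lost from C9 or C5, or the Lewis acid may be held by the C12 ketone while the exocyclic alkene attacks the developing cation or the new aldehyde. The fallback moves the ring contraction ahead of ring D, where neither the bridged ketone nor the exocyclic alkene exists; it does not remove the risk of hydride shift. It sets out from 20: the same aluminium reagent should give the tricyclic aldehyde F2, which is masked as its dimethyl acetal F3 (HC(OMe)3, PPTS, MeOH). Conjugate reduction and silylation as in step 13 give the silyl enol ether F4, and the gold cyclization of step 14 gives the tetracyclic acetal F5. Mild aqueous acid (PPTS, acetone/water) releases the aldehyde, and the route is rejoined at 24.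

Step 7. Enamine formation at the congested α-branched aldehyde may be slow, and the ring ketone may aldolize through C20 onto the aldehyde instead of the methyl ketone. The fallback reverses the order of the two Michael additions. It sets out from 10 and 12: amine-catalysed Michael addition of the unbranched aldehyde to methyl vinyl ketone should give 5-oxo-2-[3-(trimethylsilyl)prop-2-ynyl]hexanal F6. Its enamine then adds to the more electrophilic acceptor 8, forming quaternary C8 and giving 13, which condenses under the conditions of step 7. It comes back to the route at 14.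

**Further compounds**

F1 | step 10 | C10 alkenyl pinacol boronate corresponding to 17 | C[C@@]1(C(=O)OC(C)(C)C)CCCC=C(B2OC(C)(C)C(C)(C)O2)[C@@H]1C(C(=O)OC)C3(CC#C[Si](C)(C)C)C=CC(=O)C=C3
F2 | step 15 | tricyclic aldehyde (ring A contracted, C20 formyl α on C10, ring C enone, terminal alkyne, dimethyl ester) | C#CC[C@]12C=CC(=O)C[C@H]1[C@]3(C=O)CCC[C@@](C)(C(=O)OC)[C@H]3[C@@H]2C(=O)OC
F3 | step 15 | dimethyl acetal of F2 | C#CC[C@]12C=CC(=O)C[C@H]1[C@]3(C(OC)OC)CCC[C@@](C)(C(=O)OC)[C@H]3[C@@H]2C(=O)OC
F4 | step 15 | tert-butyldimethylsilyl enol ether (C12=C13) of the acetal | C#CC[C@]12CC=C(O[Si](C)(C)C(C)(C)C)C[C@H]1[C@]3(C(OC)OC)CCC[C@@](C)(C(=O)OC)[C@H]3[C@@H]2C(=O)OC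
F5 | step 15 | tetracyclic dimethyl acetal of 24 | C=C1C[C@]23C[C@H]1C(=O)C[C@H]2[C@]1(C(OC)OC)CCC[C@@](C)(C(=O)OC)[C@H]1[C@@H]3C(=O)OC
F6 | step 7 | 5-oxo-2-[3-(trimethylsilyl)prop-2-ynyl]hexanal | O=CC(CC#C[Si](C)(C)C)CCC(C)=O
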